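**Retrosynthetic overview**

1. Target 34 comes from bis-acetylation of triol 33. The ring C5‑OH/C6=CH2 unit comes from an α‑5,6‑epoxide by aluminium amide isomerisation. The C7 carbinol comes from Felkin–Anh addition of side-chain Grignard reagent 30 to methyl ketone 25.
2. Ketone 25 (C1 stereocentre) comes from face-selective hydrogenation of cyclopentenyl methyl ketone 23, made from enol triflate 21 of trans-hydroazulenone 19.
3. Ketone 19 comes from bicyclic ketone 13 by radical removal of the C3 carbonyl and oxidation at C1. The seven-membered ring is formed second, by ring-closing metathesis of 12.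
4. Ketone 12 comes from anti conjugate addition and anti allylation on the pre-formed five-membered ring of (R)-4-silyloxy-2-methylcyclopentenone 7, which comes from lipase desymmetrisation of meso diol 1.
5. Side chain 29 comes from Shi epoxidation of homoprenyl bromide 26, epoxide-to-allylic-alcohol isomerisation and silylation.

Assumption: bicyclic compounds carry azulene locants (C1 = side-chain carbon, C3a = methyl-bearing ring-fusion carbon, C5/C6 = oxygenated and methyl(ene)-bearing carbons of the seven-membered ring, C8a = ring-fusion CH); 1, 8 and 26 are purchased.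

**Route**

Step 1
Reactants: 1 cis-cyclopent-4-ene-1,3-diol (meso, achiral)
Product: 2 (1S,4R)-4-hydroxycyclopent-2-en-1-yl acetate
Conditions: porcine pancreatic lipase (pancreatin), vinyl acetate, Et3N, THF, rt
Reagents that add atoms: vinyl acetate, C=COC(C)=O
Why: Lipase-catalysed enantiotopos-selective transesterification (enzymatic desymmetrisation) acetylates only one of the two mirror-related hydroxyls, so the enzyme fixes the absolute configuration of the free (4R) carbinol carbon, which later becomes C1 of the hydroazulene.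

Step 2
Reactants: 2 (1S,4R)-4-hydroxycyclopent-2-en-1-yl acetate
Product: 3 (1S,4R)-4-[(tert-butyldimethylsilyl)oxy]cyclopent-2-en-1-yl acetate
Conditions: TBSCl, imidazole, DMF, rt
Reagents that add atoms: tert-butyldimethylsilyl chloride, CC(C)(C)[Si](C)(C)Cl
Why: Routine silylation of the free secondary alcohol; no stereocentre is touched.

Step 3
Reactants: 3 (1S,4R)-4-[(tert-butyldimethylsilyl)oxy]cyclopent-2-en-1-yl acetate
Product: 4 (1S,4R)-4-[(tert-butyldimethylsilyl)oxy]cyclopent-2-en-1-ol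
Conditions: K2CO3 (cat.), MeOH, 0 °C to rt
Reagents that add atoms: none
Why: Mild transesterification (methanolysis) removes the acetate while the silyl ether survives.

Step 4
Reactants: 4 (1S,4R)-4-[(tert-butyldimethylsilyl)oxy]cyclopent-2-en-1-ol
Product: 5 (4R)-4-[(tert-butyldimethylsilyl)oxy]cyclopent-2-en-1-one
Conditions: MnO2, CH2Cl2, rt
Reagents that add atoms: none
Why: Allylic alcohol oxidation under neutral conditions puts the carbonyl on the former acetate carbon and leaves the silyloxy stereocentre as R.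

Step 5
Reactants: 5 (4R)-4-[(tert-butyldimethylsilyl)oxy]cyclopent-2-en-1-one
Product: 6 (4R)-4-[(tert-butyldimethylsilyl)oxy]-2-iodocyclopent-2-en-1-one
Conditions: I2, pyridine, CH2Cl2, 0 °C to rt
Reagents that add atoms: iodine, II
Why: α-Iodination of the enone by pyridine conjugate addition, iodination of the enolate and elimination (Baylis–Hillman-type mechanism), which does not disturb the γ-silyloxy centre.

Step 6
Reactants: 6 (4R)-4-[(tert-butyldimethylsilyl)oxy]-2-iodocyclopent-2-en-1-one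
Product: 7 (4R)-4-[(tert-butyldimethylsilyl)oxy]-2-methylcyclopent-2-en-1-one
Conditions: Me4Sn, Pd2(dba)3 (2.5 mol%), AsPh3, CuI, NMP, 60 °C
Reagents that add atoms: tetramethylstannane, C[Sn](C)(C)C
Why: Stille cross-coupling of the α-iodoenone runs under neutral conditions, so the base-sensitive β-silyloxy enone is not eliminated.

Step 7
Reactants: 7 (4R)-4-[(tert-butyldimethylsilyl)oxy]-2-methylcyclopent-2-en-1-one; 8 4-bromo-2-methylbut-1-ene
Product: 10 tert-butyl({(1R,2R)-3-methyl-2-(3-methylbut-3-en-1-yl)-4-[(trimethylsilyl)oxy]cyclopent-3-en-1-yl}oxy)dimethylsilane, via Grignard reagent 9 (not isolated)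
Conditions: 8, Mg, THF, rt; then CuBr·SMe2 (10 mol%), TMSCl, HMPA, 7, THF, −78 °C; Et3N
Reagents that add atoms: chlorotrimethylsilane, C[Si](C)(C)Cl
Why: Copper-catalysed conjugate addition of the Grignard reagent occurs anti to the C4 silyloxy group (prostaglandin-type control), setting the future C8a centre, and TMSCl traps the enolate regiospecifically.

Step 8
Reactants: 10 tert-butyl({(1R,2R)-3-methyl-2-(3-methylbut-3-en-1-yl)-4-[(trimethylsilyl)oxy]cyclopent-3-en-1-yl}oxy)dimethylsilane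
Product: 12 (2R,3R,4R)-4-[(tert-butyldimethylsilyl)oxy]-2-methyl-3-(3-methylbut-3-en-1-yl)-2-(prop-2-en-1-yl)cyclopentan-1-one, via lithium enolate 11 (not isolated)
Conditions: MeLi, THF, 0 °C; then HMPA, allyl iodide, −78 to −40 °C
Reagents that add atoms: allyl iodide, C=CCI
Why: MeLi cleaves the silyl enol ether to a regiodefined enolate whose C-allylation occurs anti to the neighbouring C3 chain, creating the quaternary centre with methyl cis to that chain (the future trans ring fusion).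

Step 9
Reactants: 12 (2R,3R,4R)-4-[(tert-butyldimethylsilyl)oxy]-2-methyl-3-(3-methylbut-3-en-1-yl)-2-(prop-2-en-1-yl)cyclopentan-1-one
Product: 13 (1R,3aR,8aR)-1-[(tert-butyldimethylsilyl)oxy]-3a,6-dimethyl-1,3a,4,7,8,8a-hexahydroazulen-3(2H)-one (trans-fused)
Conditions: second-generation Grubbs catalyst (5 mol%), CH2Cl2 (0.005 M), 40 °C
Reagents that add atoms: none
Why: Ring-closing metathesis of the allyl group with the 1,1-disubstituted alkene closes the seven-membered ring as a trisubstituted cycloheptene, with ethene loss as driving force.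

Step 10
Reactants: 13 (1R,3aR,8aR)-1-[(tert-butyldimethylsilyl)oxy]-3a,6-dimethyl-1,3a,4,7,8,8a-hexahydroazulen-3(2H)-one
Product: 14 (1R,3R,3aR,8aR)-1-[(tert-butyldimethylsilyl)oxy]-3a,6-dimethyl-1,2,3,3a,4,7,8,8a-octahydroazulen-3-ol
Conditions: NaBH4, MeOH, −20 °C
Reagents that add atoms: none
Why: Hydride reduction removes the elimination-prone β-silyloxy ketone at once, with attack anti to the angular methyl giving mainly the 3R alcohol (the C3 configuration is irrelevant because this carbon is deoxygenated next).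

Step 11
Reactants: 14 (1R,3R,3aR,8aR)-1-[(tert-butyldimethylsilyl)oxy]-3a,6-dimethyl-1,2,3,3a,4,7,8,8a-octahydroazulen-3-ol
Product: 16 O-{(1R,3R,3aR,8aR)-1-[(tert-butyldimethylsilyl)oxy]-3a,6-dimethyl-1,2,3,3a,4,7,8,8a-octahydroazulen-3-yl} S-methyl carbonodithioate, via sodium xanthate salt 15 (not isolated)
Conditions: NaH, THF, 0 °C; CS2; then MeI, rt
Reagents that add atoms: carbon disulfide, S=C=S; iodomethane, CI
Why: Xanthate formation works on hindered secondary alkoxides, and the trans-1,3 arrangement of hydroxyl and silyl ether prevents silyl migration.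

Step 12
Reactants: 16 O-{(1R,3R,3aR,8aR)-1-[(tert-butyldimethylsilyl)oxy]-3a,6-dimethyl-1,2,3,3a,4,7,8,8a-octahydroazulen-3-yl} S-methyl carbonodithioate
Product: 17 tert-butyl{[(1R,3aR,8aR)-3a,6-dimethyl-1,2,3,3a,4,7,8,8a-octahydroazulen-1-yl]oxy}dimethylsilane
Conditions: Bu3SnH, azobisisobutyronitrile (cat.), toluene, 110 °C
Reagents that add atoms: none
Why: Barton–McCombie radical deoxygenation turns C3 into CH2, and the secondary radical has no favourable cyclisation onto the ring alkene (only four-membered or 5-endo closures).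

Step 13
Reactants: 17 tert-butyl{[(1R,3aR,8aR)-3a,6-dimethyl-1,2,3,3a,4,7,8,8a-octahydroazulen-1-yl]oxy}dimethylsilane
Product: 18 (1R,3aR,8aR)-3a,6-dimethyl-1,2,3,3a,4,7,8,8a-octahydroazulen-1-ol
Conditions: TBAF, THF, rt
Reagents that add atoms: none
Why: Fluoride-mediated desilylation; nothing else in the molecule reacts.

Step 14
Reactants: 18 (1R,3aR,8aR)-3a,6-dimethyl-1,2,3,3a,4,7,8,8a-octahydroazulen-1-ol
Product: 19 (3aR,8aR)-3a,6-dimethyl-3,3a,4,7,8,8a-hexahydroazulen-1(2H)-one (trans-fused)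
Conditions: Dess–Martin periodinane, NaHCO3, CH2Cl2, rt
Reagents that add atoms: none
Why: Buffered hypervalent-iodine oxidation gives the C1 ketone without epimerising the adjacent ring-fusion centre C8a.

Step 15
Reactants: 19 (3aR,8aR)-3a,6-dimethyl-3,3a,4,7,8,8a-hexahydroazulen-1(2H)-one
Product: 21 (3aS,8aR)-3a,6-dimethyl-3,3a,4,7,8,8a-hexahydroazulen-1-yl trifluoromethanesulfonate, via potassium enolate 20 (not isolated)
Conditions: KN(SiMe3)2, THF, −78 °C; then PhNTf2, −78 to 0 °C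
Reagents that add atoms: N-phenylbis(trifluoromethanesulfonimide), O=S(=O)(N(c1ccccc1)S(=O)(=O)C(F)(F)F)C(F)(F)F
Why: Kinetic deprotonation takes the C2 methylene proton and not the hindered ring-fusion proton, so O-triflation gives the C1=C2 enol triflate with C8a intact (the 3a descriptor changes only through CIP priorities).

Step 16
Reactants: 21 (3aS,8aR)-3a,6-dimethyl-3,3a,4,7,8,8a-hexahydroazulen-1-yl trifluoromethanesulfonate
Product: 23 1-[(3aS,8aR)-3a,6-dimethyl-3,3a,4,7,8,8a-hexahydroazulen-1-yl]ethan-1-one, via ethoxydiene 22 (not isolated)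
Conditions: tributyl(1-ethoxyvinyl)stannane, Pd(PPh3)4 (5 mol%), LiCl, THF, 65 °C; then 1 M HCl, rt
Reagents that add atoms: tributyl(1-ethoxyvinyl)stannane, C=C(OCC)[Sn](CCCC)(CCCC)CCCC; water, O
Why: Stille coupling of the enol triflate with an acetyl-anion equivalent, then enol ether hydrolysis, gives the conjugated methyl ketone.

Step 17
Reactants: 23 1-[(3aS,8aR)-3a,6-dimethyl-3,3a,4,7,8,8a-hexahydroazulen-1-yl]ethan-1-one
Product: 24 1-[(3aR,5S,6R,8aR)-5,6-epoxy-3a,6-dimethyl-3,3a,4,5,6,7,8,8a-octahydroazulen-1-yl]ethan-1-one (α-epoxide)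
Conditions: mCPBA, NaHCO3, CH2Cl2, 0 °C
Reagents that add atoms: 3-chloroperbenzoic acid, OOC(=O)c1cccc(Cl)c1
Why: Prilezhaev epoxidation takes only the electron-rich trisubstituted ring alkene (the enone alkene is inert) and attacks the face opposite the axial angular methyl of the locked trans-fused cycloheptene, setting C5 (S).

Step 18
Reactants: 24 1-[(3aR,5S,6R,8aR)-5,6-epoxy-3a,6-dimethyl-3,3a,4,5,6,7,8,8a-octahydroazulen-1-yl]ethan-1-one
Product: 25 1-[(1S,3aR,5S,6R,8aS)-5,6-epoxy-3a,6-dimethyldecahydroazulen-1-yl]ethan-1-one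
Conditions: H2 (1 atm), Pd/C (10%), EtOAc, rt
Reagents that add atoms: none
Why: Heterogeneous syn hydrogenation of the enone alkene from the α face, away from the C8 methylene on C8a and the angular methyl, places H-1 α and the acetyl group β (C1 = S), as in 16-ene-20-ketosteroids.

Step 19
Reactants: 26 5-bromo-2-methylpent-2-ene
Product: 27 (3S)-3-(2-bromoethyl)-2,2-dimethyloxirane
Conditions: 1,2:4,5-di-O-isopropylidene-β-L-erythro-2,3-hexodiulo-2,6-pyranose (L-fructose-derived Shi ketone, 30 mol%), KHSO5 (as 2KHSO5·KHSO4·K2SO4), K2CO3, Bu4NHSO4, MeCN/dimethoxymethane/aq. buffer pH 10.5, 0 °C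
Reagents that add atoms: potassium peroxymonosulfate, [K+].[O-]S(=O)(=O)OO
Why: Shi asymmetric epoxidation (chiral dioxirane, spiro transition state) of the trisubstituted alkene sets the side-chain stereocentre by catalyst control; the L-derived ketone gives the S epoxide.

Step 20
Reactants: 27 (3S)-3-(2-bromoethyl)-2,2-dimethyloxirane
Product: 28 (3S)-5-bromo-2-methylpent-1-en-3-ol
Conditions: 2,2,6,6-tetramethylpiperidine, n-BuLi, then Et2AlCl (gives diethylaluminium 2,2,6,6-tetramethylpiperidide), toluene, 0 °C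
Reagents that add atoms: none
Why: Aluminium amide-promoted syn β-elimination of the epoxide (Yamamoto isomerisation) removes a methyl proton and gives the isopropenyl carbinol with the C–O bond, hence the S configuration, retained.

Step 21
Reactants: 28 (3S)-5-bromo-2-methylpent-1-en-3-ol
Product: 29 {[(3S)-5-bromo-2-methylpent-1-en-3-yl]oxy}(tert-butyl)dimethylsilane
Conditions: TBSCl, imidazole, DMF, rt
Reagents that add atoms: tert-butyldimethylsilyl chloride, CC(C)(C)[Si](C)(C)Cl
Why: Silylation protects the allylic alcohol so that the bromide can be turned into a Grignard reagent.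

Step 22
Reactants: 25 1-[(1S,3aR,5S,6R,8aS)-5,6-epoxy-3a,6-dimethyldecahydroazulen-1-yl]ethan-1-one; 29 {[(3S)-5-bromo-2-methylpent-1-en-3-yl]oxy}(tert-butyl)dimethylsilane
Product: 31 (2S,5S)-5-[(tert-butyldimethylsilyl)oxy]-2-[(1S,3aR,5S,6R,8aS)-5,6-epoxy-3a,6-dimethyldecahydroazulen-1-yl]-6-methylhept-6-en-2-ol, via side-chain Grignard reagent 30 (not isolated)
Conditions: 29, Mg, THF, 40 °C; CeCl3, THF, −78 °C; then 25, −78 to 0 °C
Reagents that add atoms: none
Why: CeCl3-promoted Grignard addition suppresses enolisation of the methyl ketone, and Felkin–Anh attack (C8a as the large group, as in 20-ketosteroid additions) gives the 7S tertiary carbinol, the minor epimer being removed by chromatography.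

Step 23
Reactants: 31 (2S,5S)-5-[(tert-butyldimethylsilyl)oxy]-2-[(1S,3aR,5S,6R,8aS)-5,6-epoxy-3a,6-dimethyldecahydroazulen-1-yl]-6-methylhept-6-en-2-ol
Product: 32 (1S,3aR,5S,8aS)-1-{(2S,5S)-5-[(tert-butyldimethylsilyl)oxy]-2-hydroxy-6-methylhept-6-en-2-yl}-3a-methyl-6-methylidenedecahydroazulen-5-ol
Conditions: 2,2,6,6-tetramethylpiperidine, n-BuLi, then Et2AlCl (5 equiv of diethylaluminium 2,2,6,6-tetramethylpiperidide), toluene, 0 °C to rt
Reagents that add atoms: none
Why: The same epoxide-to-allylic-alcohol isomerisation removes a proton from the C6 methyl (cis to H-5, least hindered), giving the exocyclic methylene and the secondary 5α alcohol with retention at C5 (S).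

Step 24
Reactants: 32 (1S,3aR,5S,8aS)-1-{(2S,5S)-5-[(tert-butyldimethylsilyl)oxy]-2-hydroxy-6-methylhept-6-en-2-yl}-3a-methyl-6-methylidenedecahydroazulen-5-ol
Product: 33 (1S,3aR,5S,8aS)-1-[(2S,5S)-2,5-dihydroxy-6-methylhept-6-en-2-yl]-3a-methyl-6-methylidenedecahydroazulen-5-ol
Conditions: TBAF, THF, rt
Reagents that add atoms: none
Why: Fluoride cleaves the one remaining silyl ether without affecting the alkenes or alcohols.

Step 25
Reactants: 33 (1S,3aR,5S,8aS)-1-[(2S,5S)-2,5-dihydroxy-6-methylhept-6-en-2-yl]-3a-methyl-6-methylidenedecahydroazulen-5-ol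
Product: 34 (1S,3aR,5S,8aS)-1-[(2S,5S)-5-(acetyloxy)-2-hydroxy-6-methylhept-6-en-2-yl]-3a-methyl-6-methylidenedecahydroazulen-5-yl acetate
Conditions: Ac2O, pyridine, 4-(dimethylamino)pyridine (cat.), CH2Cl2, 0 °C to rt
Reagents that add atoms: acetic anhydride, CC(=O)OC(C)=O
Why: Nucleophilic-catalysed acylation esterifies the two secondary allylic alcohols, while the hindered tertiary C7 alcohol stays free under these mild conditions.

**Compound list**

1 | cis-cyclopent-4-ene-1,3-diol (meso) | O[C@@H]1C=C[C@H](O)C1 | starting material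
2 | (1S,4R)-4-hydroxycyclopent-2-en-1-yl acetate | CC(=O)O[C@@H]1C=C[C@H](O)C1 | intermediate
3 | (1S,4R)-4-[(tert-butyldimethylsilyl)oxy]cyclopent-2-en-1-yl acetate | CC(=O)O[C@@H]1C=C[C@H](O[Si](C)(C)C(C)(C)C)C1 | intermediate
4 | (1S,4R)-4-[(tert-butyldimethylsilyl)oxy]cyclopent-2-en-1-ol | O[C@@H]1C=C[C@H](O[Si](C)(C)C(C)(C)C)C1 | intermediate
5 | (4R)-4-[(tert-butyldimethylsilyl)oxy]cyclopent-2-en-1-one | O=C1C=C[C@H](O[Si](C)(C)C(C)(C)C)C1 | intermediate
6 | (4R)-4-[(tert-butyldimethylsilyl)oxy]-2-iodocyclopent-2-en-1-one | O=C1C(I)=C[C@H](O[Si](C)(C)C(C)(C)C)C1 | intermediate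
7 | (4R)-4-[(tert-butyldimethylsilyl)oxy]-2-methylcyclopent-2-en-1-one | O=C1C(C)=C[C@H](O[Si](C)(C)C(C)(C)C)C1 | intermediate
8 | 4-bromo-2-methylbut-1-ene | C=C(C)CCBr | starting material
9 | (3-methylbut-3-en-1-yl)magnesium bromide | C=C(C)CC[Mg]Br | intermediate
10 | tert-butyl({(1R,2R)-3-methyl-2-(3-methylbut-3-en-1-yl)-4-[(trimethylsilyl)oxy]cyclopent-3-en-1-yl}oxy)dimethylsilane | CC(C)(C)[Si](C)(C)O[C@@H]1CC(O[Si](C)(C)C)=C(C)[C@H]1CCC(C)=C | intermediate
11 | lithium (3R,4R)-4-[(tert-butyldimethylsilyl)oxy]-2-methyl-3-(3-methylbut-3-en-1-yl)cyclopent-1-en-1-olate | CC(C)(C)[Si](C)(C)O[C@@H]1CC(O[Li])=C(C)[C@H]1CCC(C)=C | intermediate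
12 | (2R,3R,4R)-4-[(tert-butyldimethylsilyl)oxy]-2-methyl-3-(3-methylbut-3-en-1-yl)-2-(prop-2-en-1-yl)cyclopentan-1-one | CC(C)(C)[Si](C)(C)O[C@@H]1CC(=O)[C@](C)(CC=C)[C@H]1CCC(C)=C | intermediate
13 | (1R,3aR,8aR)-1-[(tert-butyldimethylsilyl)oxy]-3a,6-dimethyl-1,3a,4,7,8,8a-hexahydroazulen-3(2H)-one | CC(C)(C)[Si](C)(C)O[C@@H]1CC(=O)[C@]2(C)CC=C(C)CC[C@@H]12 | intermediate
14 | (1R,3R,3aR,8aR)-1-[(tert-butyldimethylsilyl)oxy]-3a,6-dimethyl-1,2,3,3a,4,7,8,8a-octahydroazulen-3-ol | CC(C)(C)[Si](C)(C)O[C@@H]1C[C@@H](O)[C@]2(C)CC=C(C)CC[C@@H]12 | intermediate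
15 | sodium O-{(1R,3R,3aR,8aR)-1-[(tert-butyldimethylsilyl)oxy]-3a,6-dimethyl-1,2,3,3a,4,7,8,8a-octahydroazulen-3-yl} carbonodithioate | CC(C)(C)[Si](C)(C)O[C@@H]1C[C@@H](OC(=S)[S-])[C@]2(C)CC=C(C)CC[C@@H]12.[Na+] | intermediate
16 | O-{(1R,3R,3aR,8aR)-1-[(tert-butyldimethylsilyl)oxy]-3a,6-dimethyl-1,2,3,3a,4,7,8,8a-octahydroazulen-3-yl} S-methyl carbonodithioate | CC(C)(C)[Si](C)(C)O[C@@H]1C[C@@H](OC(=S)SC)[C@]2(C)CC=C(C)CC[C@@H]12 | intermediate
17 | tert-butyl{[(1R,3aR,8aR)-3a,6-dimethyl-1,2,3,3a,4,7,8,8a-octahydroazulen-1-yl]oxy}dimethylsilane | CC(C)(C)[Si](C)(C)O[C@@H]1CC[C@]2(C)CC=C(C)CC[C@@H]12 | intermediate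
18 | (1R,3aR,8aR)-3a,6-dimethyl-1,2,3,3a,4,7,8,8a-octahydroazulen-1-ol | O[C@@H]1CC[C@]2(C)CC=C(C)CC[C@@H]12 | intermediate
19 | (3aR,8aR)-3a,6-dimethyl-3,3a,4,7,8,8a-hexahydroazulen-1(2H)-one | O=C1CC[C@]2(C)CC=C(C)CC[C@@H]12 | intermediate
20 | potassium (3aS,8aR)-3a,6-dimethyl-3,3a,4,7,8,8a-hexahydroazulen-1-olate | [K]OC1=CC[C@]2(C)CC=C(C)CC[C@@H]12 | intermediate
21 | (3aS,8aR)-3a,6-dimethyl-3,3a,4,7,8,8a-hexahydroazulen-1-yl trifluoromethanesulfonate | O=S(=O)(OC1=CC[C@]2(C)CC=C(C)CC[C@@H]12)C(F)(F)F | intermediate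
22 | (3aS,8aR)-1-(1-ethoxyethenyl)-3a,6-dimethyl-3,3a,4,7,8,8a-hexahydroazulene | C=C(OCC)C1=CC[C@]2(C)CC=C(C)CC[C@@H]12 | intermediate
23 | 1-[(3aS,8aR)-3a,6-dimethyl-3,3a,4,7,8,8a-hexahydroazulen-1-yl]ethan-1-one | CC(=O)C1=CC[C@]2(C)CC=C(C)CC[C@@H]12 | intermediate
24 | 1-[(3aR,5S,6R,8aR)-5,6-epoxy-3a,6-dimethyl-3,3a,4,5,6,7,8,8a-octahydroazulen-1-yl]ethan-1-one | CC(=O)C1=CC[C@]2(C)C[C@@H]3O[C@]3(C)CC[C@@H]12 | intermediate
25 | 1-[(1S,3aR,5S,6R,8aS)-5,6-epoxy-3a,6-dimethyldecahydroazulen-1-yl]ethan-1-one | CC(=O)[C@H]1CC[C@]2(C)C[C@@H]3O[C@]3(C)CC[C@@H]12 | intermediate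
26 | 5-bromo-2-methylpent-2-ene | CC(C)=CCCBr | starting material
27 | (3S)-3-(2-bromoethyl)-2,2-dimethyloxirane | BrCC[C@@H]1OC1(C)C | intermediate
28 | (3S)-5-bromo-2-methylpent-1-en-3-ol | C=C(C)[C@H](CCBr)O | intermediate
29 | {[(3S)-5-bromo-2-methylpent-1-en-3-yl]oxy}(tert-butyl)dimethylsilane | C=C(C)[C@H](CCBr)O[Si](C)(C)C(C)(C)C | intermediate
30 | {(3S)-3-[(tert-butyldimethylsilyl)oxy]-4-methylpent-4-en-1-yl}magnesium bromide | C=C(C)[C@H](CC[Mg]Br)O[Si](C)(C)C(C)(C)C | intermediate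
31 | (2S,5S)-5-[(tert-butyldimethylsilyl)oxy]-2-[(1S,3aR,5S,6R,8aS)-5,6-epoxy-3a,6-dimethyldecahydroazulen-1-yl]-6-methylhept-6-en-2-ol | C=C(C)[C@H](CC[C@](C)(O)[C@H]1CC[C@]2(C)C[C@@H]3O[C@]3(C)CC[C@@H]12)O[Si](C)(C)C(C)(C)C | intermediate
32 | (1S,3aR,5S,8aS)-1-{(2S,5S)-5-[(tert-butyldimethylsilyl)oxy]-2-hydroxy-6-methylhept-6-en-2-yl}-3a-methyl-6-methylidenedecahydroazulen-5-ol | C=C(C)[C@H](CC[C@](C)(O)[C@H]1CC[C@]2(C)C[C@H](O)C(=C)CC[C@@H]12)O[Si](C)(C)C(C)(C)C | intermediate
33 | (1S,3aR,5S,8aS)-1-[(2S,5S)-2,5-dihydroxy-6-methylhept-6-en-2-yl]-3a-methyl-6-methylidenedecahydroazulen-5-ol | C=C(C)[C@H](CC[C@](C)(O)[C@H]1CC[C@]2(C)C[C@H](O)C(=C)CC[C@@H]12)O | intermediate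
34 | (1S,3aR,5S,8aS)-1-[(2S,5S)-5-(acetyloxy)-2-hydroxy-6-methylhept-6-en-2-yl]-3a-methyl-6-methylidenedecahydroazulen-5-yl acetate | C=C(C)[C@H](CC[C@](C)(O)[C@H]1CC[C@]2(C)C[C@H](OC(C)=O)C(=C)CC[C@@H]12)OC(C)=O | target

**Step count and risks**

Total step count: 25. Longest linear sequence: 22 steps (steps 1–18, then 22–25); the side chain takes 3 steps (19–21).

Three steps most likely to fail:

Step 8 (quaternary allylation). The hindered tetrasubstituted enolate 11 may alkylate slowly, and proton transfer to C5 would then expel the silyloxy group. The fallback sets out from 10 and comes back at 12. The enolate made from 10 with MeLi is O-acylated with allyl chloroformate to give the allyl enol carbonate F1. Pd(PPh3)4 in THF at rt then brings about Tsuji decarboxylative allylation, in which the palladium enolate and allyl fragment recombine under neutral conditions, again anti to the C3 chain, to give 12.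

Step 22 (C7 carbinol). The sense or level of 1,2-induction may not follow the Felkin–Anh prediction. The fallback sets out from 21 and comes back at 31, and it introduces the two carbon groups on C7 in the reverse order. Triflate 21 is aminocarbonylated (Pd(OAc)2, Ph2P(CH2)3PPh2, CO 1 atm, MeNHOMe·HCl, Et3N, DMF, 60 °C) to the unsaturated Weinreb amide F2. This is epoxidised with mCPBA to the epoxy amide F3 and hydrogenated over Pd/C to the saturated amide F4, with the same facial control as in steps 17 and 18. Grignard reagent 30 converts F4 into the side-chain ketone F5, and MeMgBr/CeCl3 then adds methyl to the diastereoface that the chain nucleophile would have attacked. This inverts the C7 outcome and delivers 31 if step 22 favours the wrong epimer.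

Step 23 (late epoxide isomerisation). The elimination may give the endocyclic alkene or stall on the aluminium alkoxide of the free tertiary alcohol. The fallback sets out from 31 and comes back at 32. TMSOTf and 2,6-lutidine in toluene at −78 °C silylate the tertiary hydroxyl and open the activated epoxide at its tertiary carbon; DBU then removes a methyl proton by anti elimination (Noyori protocol) to give the bis(trimethylsilyl) ether F6. K2CO3 in MeOH cleaves both trimethylsilyl ethers, leaves the TBS ether in place, and returns 32.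

**Further compounds**

F1 | step 8 | (3R,4R)-4-[(tert-butyldimethylsilyl)oxy]-2-methyl-3-(3-methylbut-3-en-1-yl)cyclopent-1-en-1-yl prop-2-en-1-yl carbonate | CC(C)(C)[Si](C)(C)O[C@@H]1CC(OC(=O)OCC=C)=C(C)[C@H]1CCC(C)=C
F2 | step 22 | (3aS,8aR)-N-methoxy-N,3a,6-trimethyl-3,3a,4,7,8,8a-hexahydroazulene-1-carboxamide | CON(C)C(=O)C1=CC[C@]2(C)CC=C(C)CC[C@@H]12
F3 | step 22 | (3aR,5S,6R,8aR)-5,6-epoxy-N-methoxy-N,3a,6-trimethyl-3,3a,4,5,6,7,8,8a-octahydroazulene-1-carboxamide | CON(C)C(=O)C1=CC[C@]2(C)C[C@@H]3O[C@]3(C)CC[C@@H]12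
F4 | step 22 | (1S,3aR,5S,6R,8aS)-5,6-epoxy-N-methoxy-N,3a,6-trimethyldecahydroazulene-1-carboxamide | CON(C)C(=O)[C@H]1CC[C@]2(C)C[C@@H]3O[C@]3(C)CC[C@@H]12
F5 | step 22 | (4S)-4-[(tert-butyldimethylsilyl)oxy]-1-[(1S,3aR,5S,6R,8aS)-5,6-epoxy-3a,6-dimethyldecahydroazulen-1-yl]-5-methylhex-5-en-1-one | C=C(C)[C@H](CCC(=O)[C@H]1CC[C@]2(C)C[C@@H]3O[C@]3(C)CC[C@@H]12)O[Si](C)(C)C(C)(C)C
F6 | step 23 | tert-butyl({(3S,6S)-2-methyl-6-[(1S,3aR,5S,8aS)-3a-methyl-6-methylidene-5-[(trimethylsilyl)oxy]decahydroazulen-1-yl]-6-[(trimethylsilyl)oxy]hept-1-en-3-yl}oxy)dimethylsilane | C=C(C)[C@H](CC[C@](C)(O[Si](C)(C)C)[C@H]1CC[C@]2(C)C[C@H](O[Si](C)(C)C)C(=C)CC[C@@H]12)O[Si](C)(C)C(C)(C)C
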